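**Retrosynthetic overview**
- The C1=N ring is closed last, by Bischler–Napieralski cyclisation of an (S)-acetamide (C1–C8a bond).
- Key C–C bond: the 7,6'-biaryl bond joins two innately nucleophilic arene carbons. The dimethoxyarene carbon is made an aryl cation equivalent (ArSnBu3 → ArPb(OAc)3) and arylates the free naphthol at its ortho carbon.
- The aryl stannane comes from lithiation between the two OMe groups of an (S)-N-Boc-1-arylpropan-2-amine, made from 1-bromo-3,5-dimethoxybenzene and (S)-N-Boc-2-methylaziridine. The stereocentre is bought (L-alanine series); none is created.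
- The naphthol comes from anionic benzannulation of an ortho-allyl diethylbenzamide derived from 2-methoxy-4-methylbenzoic acid.
- Ring order: second naphthalene ring (step 3) → biaryl (step 6) → dihydroisoquinoline ring (step 8).

Assumption: the SMILES defines no axial configuration, so the biaryl axis (ortho groups OMe, OMe, OH, H) is treated as freely rotating and only the (S)-centre at C3 is controlled.

**Route**

Step 1
Reactants: 1 2-methoxy-4-methylbenzoic acid
Product: 3 N,N-diethyl-2-methoxy-4-methylbenzamide, via acid chloride 2 (not isolated)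
Conditions: SOCl2, DMF (cat.), toluene, 70 °C; concentrate; then Et2NH, aq NaOH, CH2Cl2, 0 °C → rt
Reagents that add atoms: diethylamine, CCNCC
Why: Schotten–Baumann amide formation through the acid chloride installs the tertiary amide that directs the metalation in step 2 and acts as the internal acylating group in step 3.

Step 2
Reactants: 3 N,N-diethyl-2-methoxy-4-methylbenzamide
Product: 6 N,N-diethyl-2-allyl-6-methoxy-4-methylbenzamide, via aryllithium 4 (not isolated), via arylmagnesium bromide 5 (not isolated)
Conditions: s-BuLi, TMEDA, THF, −78 °C; MgBr2·OEt2, −78 → 0 °C; allyl bromide, 0 °C → rt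
Reagents that add atoms: allyl bromide, C=CCBr
Why: Directed ortho-metalation by the diethylamide removes the only hydrogen ortho to it, and lithium-to-magnesium exchange lets the aryl anion be allylated cleanly by allyl bromide.

Step 3
Reactants: 6 N,N-diethyl-2-allyl-6-methoxy-4-methylbenzamide
Product: 8 8-methoxy-6-methylnaphthalen-1-ol, via allyllithium 7 (not isolated)
Conditions: LiN(i-Pr)2 (2.5 equiv), THF, −78 °C → rt; aq NH4Cl
Reagents that add atoms: none
Why: Anionic benzannulation of an ortho-allylbenzamide (Snieckus type), in which the delocalised benzylic allyl anion attacks the amide carbonyl through its terminal carbon in a 6-membered ring closure and loss of LiNEt2 then tautomerisation gives the 1-naphthol with OH peri to OMe by construction.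

Step 4
Reactants: 9 1-bromo-3,5-dimethoxybenzene, 10 tert-butyl (2S)-2-methylaziridine-1-carboxylate
Product: 12 tert-butyl N-[(2S)-1-(3,5-dimethoxyphenyl)propan-2-yl]carbamate, via aryl Grignard reagent 11 (not isolated)
Conditions: Mg, THF, reflux; then CuBr·SMe2 (10 mol %), 10, THF, −30 → 0 °C; aq NH4Cl
Reagents that add atoms: none
Why: Copper-catalysed SN2 ring opening of an N-Boc aziridine by an aryl Grignard reagent occurs at the unsubstituted CH2, so the (S)-centre of the aziridine is carried over untouched.

Step 5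
Reactants: 12 tert-butyl N-[(2S)-1-(3,5-dimethoxyphenyl)propan-2-yl]carbamate
Product: 14 tert-butyl N-[(2S)-1-[3,5-dimethoxy-4-(tributylstannyl)phenyl]propan-2-yl]carbamate, via N,4-dilithio species 13 (not isolated)
Conditions: n-BuLi (2.4 equiv), TMEDA, THF, −78 → 0 °C; Bu3SnCl (1.1 equiv), −78 °C → rt; aq NH4Cl
Reagents that add atoms: tributyltin chloride, CCCC[Sn](Cl)(CCCC)CCCC
Why: Directed ortho-metalation in which, after N–H deprotonation, the second equivalent of n-BuLi lithiates the position flanked by both methoxy groups (as with 5-alkylresorcinol dimethyl ethers) and Bu3SnCl traps the aryllithium, while the N-lithio carbamate protects the stereocentre from alpha-deprotonation.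

Step 6 (key step)
Reactants: 14 tert-butyl N-[(2S)-1-[3,5-dimethoxy-4-(tributylstannyl)phenyl]propan-2-yl]carbamate, 8 8-methoxy-6-methylnaphthalen-1-ol
Product: 16 tert-butyl N-[(2S)-1-[4-(1-hydroxy-8-methoxy-6-methylnaphthalen-2-yl)-3,5-dimethoxyphenyl]propan-2-yl]carbamate, via aryllead triacetate 15 (not isolated)
Conditions: Pb(OAc)4 (1.0 equiv), Hg(OAc)2 (10 mol %), CHCl3, 40 °C; then 8 (1.3 equiv), pyridine (3 equiv), CHCl3, 60 °C
Reagents that add atoms: none
Why: Pinhey arylation, in which tin-to-lead exchange turns the normally nucleophilic ring carbon into an aryl cation equivalent on tetravalent lead that binds the naphthoxide and transfers the aryl group to the only free ortho carbon by ligand coupling with reduction to divalent lead, so two innately nucleophilic arene carbons are joined without halogenation or protection and no stereocentre is formed.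

Step 7
Reactants: 16 tert-butyl N-[(2S)-1-[4-(1-hydroxy-8-methoxy-6-methylnaphthalen-2-yl)-3,5-dimethoxyphenyl]propan-2-yl]carbamate
Product: 18 2-[4-[(2S)-2-acetamidopropyl]-2,6-dimethoxyphenyl]-8-methoxy-6-methylnaphthalen-1-yl acetate, via amine hydrochloride 17 (not isolated)
Conditions: 4 M HCl in dioxane, 0 °C → rt; concentrate; Ac2O, pyridine, DMAP (cat.), CH2Cl2, rt
Reagents that add atoms: acetic anhydride, CC(=O)OC(C)=O
Why: Acidolytic Boc cleavage followed by exhaustive acetylation gives the acetamide needed for ring closure and at the same time masks the naphthol as its acetate against POCl3.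

Step 8
Reactants: 18 2-[4-[(2S)-2-acetamidopropyl]-2,6-dimethoxyphenyl]-8-methoxy-6-methylnaphthalen-1-yl acetate
Product: 20 2-[(3S)-6,8-dimethoxy-1,3-dimethyl-3,4-dihydroisoquinolin-7-yl]-8-methoxy-6-methylnaphthalen-1-ol, via O-acetyl dihydroisoquinoline 19 (not isolated)
Conditions: POCl3, MeCN, 80 °C; concentrate; K2CO3 (cat.), MeOH, rt
Reagents that add atoms: none
Why: Bischler–Napieralski cyclodehydration in which the nitrilium ion closes onto either of the two equivalent positions ortho to the side chain (each para to a methoxy group) without involving C3, and mild methanolysis then removes the naphthyl acetate while leaving the cyclic imine intact.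

**Compound list**

1 | 2-methoxy-4-methylbenzoic acid | COc1cc(C)ccc1C(=O)O | starting material
2 | 2-methoxy-4-methylbenzoyl chloride | COc1cc(C)ccc1C(=O)Cl | intermediate
3 | N,N-diethyl-2-methoxy-4-methylbenzamide | CCN(CC)C(=O)c1ccc(C)cc1OC | intermediate
4 | N,N-diethyl-2-lithio-6-methoxy-4-methylbenzamide | CCN(CC)C(=O)c1c([Li])cc(C)cc1OC | intermediate
5 | [2-(diethylcarbamoyl)-3-methoxy-5-methylphenyl]magnesium bromide | CCN(CC)C(=O)c1c([Mg]Br)cc(C)cc1OC | intermediate
6 | N,N-diethyl-2-allyl-6-methoxy-4-methylbenzamide | CCN(CC)C(=O)c1c(CC=C)cc(C)cc1OC | intermediate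
7 | benzylic allyllithium of 6 (1-lithio-1-arylprop-2-ene) | CCN(CC)C(=O)c1c(C([Li])C=C)cc(C)cc1OC | intermediate
8 | 8-methoxy-6-methylnaphthalen-1-ol | COc1cc(C)cc2cccc(O)c12 | intermediate
9 | 1-bromo-3,5-dimethoxybenzene | COc1cc(Br)cc(OC)c1 | starting material
10 | tert-butyl (2S)-2-methylaziridine-1-carboxylate | C[C@H]1CN1C(=O)OC(C)(C)C | starting material
11 | (3,5-dimethoxyphenyl)magnesium bromide | COc1cc([Mg]Br)cc(OC)c1 | intermediate
12 | tert-butyl N-[(2S)-1-(3,5-dimethoxyphenyl)propan-2-yl]carbamate | C[C@H](NC(=O)OC(C)(C)C)Cc1cc(OC)cc(OC)c1 | intermediate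
13 | N,4-dilithio derivative of 12 | C[C@H](N([Li])C(=O)OC(C)(C)C)Cc1cc(OC)c([Li])c(OC)c1 | intermediate
14 | tert-butyl N-[(2S)-1-[3,5-dimethoxy-4-(tributylstannyl)phenyl]propan-2-yl]carbamate | C[C@H](NC(=O)OC(C)(C)C)Cc1cc(OC)c([Sn](CCCC)(CCCC)CCCC)c(OC)c1 | intermediate
15 | [4-[(2S)-2-(tert-butoxycarbonylamino)propyl]-2,6-dimethoxyphenyl]lead triacetate | C[C@H](NC(=O)OC(C)(C)C)Cc1cc(OC)c([Pb](OC(C)=O)(OC(C)=O)OC(C)=O)c(OC)c1 | intermediate
16 | tert-butyl N-[(2S)-1-[4-(1-hydroxy-8-methoxy-6-methylnaphthalen-2-yl)-3,5-dimethoxyphenyl]propan-2-yl]carbamate | C[C@H](NC(=O)OC(C)(C)C)Cc1cc(OC)c(-c2ccc3cc(C)cc(OC)c3c2O)c(OC)c1 | intermediate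
17 | (2S)-1-[4-(1-hydroxy-8-methoxy-6-methylnaphthalen-2-yl)-3,5-dimethoxyphenyl]propan-2-amine hydrochloride | C[C@H](N)Cc1cc(OC)c(-c2ccc3cc(C)cc(OC)c3c2O)c(OC)c1.Cl | intermediate
18 | 2-[4-[(2S)-2-acetamidopropyl]-2,6-dimethoxyphenyl]-8-methoxy-6-methylnaphthalen-1-yl acetate | C[C@H](NC(C)=O)Cc1cc(OC)c(-c2ccc3cc(C)cc(OC)c3c2OC(C)=O)c(OC)c1 | intermediate
19 | 2-[(3S)-6,8-dimethoxy-1,3-dimethyl-3,4-dihydroisoquinolin-7-yl]-8-methoxy-6-methylnaphthalen-1-yl acetate | CC1=N[C@@H](C)Cc2cc(OC)c(-c3ccc4cc(C)cc(OC)c4c3OC(C)=O)c(OC)c21 | intermediate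
20 | 2-[(3S)-6,8-dimethoxy-1,3-dimethyl-3,4-dihydroisoquinolin-7-yl]-8-methoxy-6-methylnaphthalen-1-ol | COc1cc2c(c(OC)c1-c1ccc3cc(C)cc(OC)c3c1O)C(C)=N[C@@H](C)C2 | target

**Step count**

Total: 8 steps. Longest linear sequence: 6 steps (steps 1, 2, 3, 6, 7, 8 from compound 1); the amine branch is 5 steps (steps 4, 5, 6, 7, 8 from compound 9).

**Three steps most likely to fail, with fallbacks**

Most at risk is step 6. The tin-to-lead exchange at a doubly ortho-substituted carbon may be slow, residual Pb(OAc)4 can oxidise the electron-rich naphthol, and an ortho-unsubstituted naphthol is a less willing partner than a hindered one. The fallback sets out from 12 and 8 and comes back at 16, and it replaces the lead chemistry by a palladium cross-coupling. Compound 12 is lithiated as in step 5 and the dilithio species 13 is quenched with 2-isopropoxy-4,4,5,5-tetramethyl-1,3,2-dioxaborolane to give tert-butyl N-[(2S)-1-[3,5-dimethoxy-4-(4,4,5,5-tetramethyl-1,3,2-dioxaborolan-2-yl)phenyl]propan-2-yl]carbamate F1. Naphthol 8 is brominated ortho to the hydroxyl with NBS and catalytic i-Pr2NH in CH2Cl2 to give 2-bromo-8-methoxy-6-methylnaphthalen-1-ol F2. Suzuki–Miyaura coupling of F1 and F2 (Pd(OAc)2, SPhos, K3PO4, toluene/H2O, 80 °C) then gives 16.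

Second is step 5. The N-lithio carbamate could steer the second lithiation to the ring position next to the side chain or to the benzylic CH2, and the electron-rich stannane can protodestannylate on silica. The fallback sets out from 9 and comes back at 14, and it makes the C–Sn bond before the side chain so that the carbamate never meets an alkyllithium. LiN(i-Pr)2 in THF at −78 °C deprotonates 9 between the two methoxy groups without bromine–lithium exchange, and Bu3SnCl gives (4-bromo-2,6-dimethoxyphenyl)tributylstannane F3. Magnesium insertion into the C–Br bond gives [3,5-dimethoxy-4-(tributylstannyl)phenyl]magnesium bromide F4. This opens aziridine 10 under the CuBr·SMe2 conditions of step 4 to give 14.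

Third is step 8. Possible problems are retro-Ritter fragmentation to the styrene, phosphorylation if the acetate is lost early, and slow closure next to the hindered biaryl. The fallback sets out from 17 and comes back at 20, and it closes the ring at the amine oxidation level and oxidises afterwards. Pictet–Spengler reaction of 17 with acetaldehyde in MeOH gives 2-[(3S)-6,8-dimethoxy-1,3-dimethyl-1,2,3,4-tetrahydroisoquinolin-7-yl]-8-methoxy-6-methylnaphthalen-1-ol F5 as a mixture of C1 epimers, which does not matter. N-Chlorination with NCS (1.0 equiv, CH2Cl2, −20 °C) gives 2-[(3S)-2-chloro-6,8-dimethoxy-1,3-dimethyl-1,2,3,4-tetrahydroisoquinolin-7-yl]-8-methoxy-6-methylnaphthalen-1-ol F6. Dehydrochlorination with DBU towards the benzylic C1 then gives 20.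

**Further compounds**

F1 | step 6 | tert-butyl N-[(2S)-1-[3,5-dimethoxy-4-(4,4,5,5-tetramethyl-1,3,2-dioxaborolan-2-yl)phenyl]propan-2-yl]carbamate | C[C@H](NC(=O)OC(C)(C)C)Cc1cc(OC)c(B2OC(C)(C)C(C)(C)O2)c(OC)c1
F2 | step 6 | 2-bromo-8-methoxy-6-methylnaphthalen-1-ol | COc1cc(C)cc2ccc(Br)c(O)c12
F3 | step 5 | (4-bromo-2,6-dimethoxyphenyl)tributylstannane | CCCC[Sn](CCCC)(CCCC)c1c(OC)cc(Br)cc1OC
F4 | step 5 | [3,5-dimethoxy-4-(tributylstannyl)phenyl]magnesium bromide | CCCC[Sn](CCCC)(CCCC)c1c(OC)cc([Mg]Br)cc1OC
F5 | step 8 | 2-[(3S)-6,8-dimethoxy-1,3-dimethyl-1,2,3,4-tetrahydroisoquinolin-7-yl]-8-methoxy-6-methylnaphthalen-1-ol | CC1N[C@@H](C)Cc2cc(OC)c(-c3ccc4cc(C)cc(OC)c4c3O)c(OC)c21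
F6 | step 8 | 2-[(3S)-2-chloro-6,8-dimethoxy-1,3-dimethyl-1,2,3,4-tetrahydroisoquinolin-7-yl]-8-methoxy-6-methylnaphthalen-1-ol | CC1N(Cl)[C@@H](C)Cc2cc(OC)c(-c3ccc4cc(C)cc(OC)c4c3O)c(OC)c21
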